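The cyclopentene (ring A) is opened at the C2–C3 bond. C2, the ring alkene carbon that carries CHO, is the α-carbon of a 3-(acetoxymethyl)enal. C3, the ring CH, is the β-carbon of a second, 2-alkyl enal whose α-carbon is C8, the side-chain CH carrying CHO. In one operation a chiral secondary amine turns the first enal into a dienamine that adds through C2 to C3: ring A closes, C3 and C8 are set, the C1=C2 enal is restored and the target forms directly. The precursor is an acyclic bis-enal monoacetate on a hexadecatetraene backbone, joined from two aldehyde halves by cross-metathesis.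

Key step: step 9

Assumption: the sense of induction is assigned from the usual shielding model of diarylprolinol silyl ethers, which predicts 3S for the (R)-amine; if the first run shows the opposite sense, the (S)-amine is used with no other change.

Step 1
Reactants: 1 geranyl bromide [(2E)-1-bromo-3,7-dimethylocta-2,6-diene]; 2 2-(2-bromoethyl)-1,3-dioxolane
Product: 4 2-[(4E)-5,9-dimethyldeca-4,8-dien-1-yl]-1,3-dioxolane, via Grignard reagent 3 (not isolated)
Conditions: 2, Mg, THF, 25 °C; then 1, Li2CuCl4 (3 mol%), THF, −10 to 0 °C
Reagents that add atoms: none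
Why: Copper-catalysed cross-coupling of a primary alkyl Grignard reagent with an allylic bromide in THF should occur at the unsubstituted allylic carbon with retention of the (E)-alkene, the acetal serving as a stable three-carbon homoenolate equivalent.

Step 2
Reactants: 4 2-[(4E)-5,9-dimethyldeca-4,8-dien-1-yl]-1,3-dioxolane
Product: 5 (5E)-6,10-dimethylundeca-5,9-dienal
Conditions: 1 M HCl, THF, 40 °C
Reagents that add atoms: water, O
Why: Acid-catalysed acetal hydrolysis should free the aldehyde under conditions too mild to protonate the trisubstituted alkenes.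

Step 3
Reactants: 5 (5E)-6,10-dimethylundeca-5,9-dienal
Product: 6 (5E)-6,10-dimethyl-2-methylideneundeca-5,9-dienal
Conditions: 37% aq. HCHO, pyrrolidine (10 mol%), EtCO2H (10 mol%), i-PrOH, 45 °C
Reagents that add atoms: formaldehyde, C=O
Why: Amine-catalysed Mannich-type α-methylenation (aminomethylation of the enamine, then β-elimination of the amine) should convert the α-unbranched aldehyde into its 2-methylene derivative without touching the isolated alkenes.

Step 4
Reactants: 7 pent-4-enoyl chloride
Product: 9 1-hydroxyhex-5-en-2-one, via silyl ester 8 (not isolated)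
Conditions: (Me3SiO)2C=CH(OSiMe3) (2 equiv), neat, 95 °C; then 0.6 M HCl, dioxane, 85 °C
Reagents that add atoms: tris(trimethylsilyloxy)ethene, C[Si](C)(C)OC=C(O[Si](C)(C)C)O[Si](C)(C)C
Why: C-Acylation of the silyl ketene acetal by the acid chloride gives silyl ester 8, whose hydrolysis releases a β-keto acid that decarboxylates to the hydroxymethyl ketone (acylation–decarboxylation synthesis of hydroxymethyl ketones).

Step 5
Reactants: 9 1-hydroxyhex-5-en-2-one
Product: 10 2-ethynylhex-5-ene-1,2-diol (racemic)
Conditions: HC≡CMgBr (3 equiv), THF, −20 to 0 °C; aq. NH4Cl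
Reagents that add atoms: ethynylmagnesium bromide, C#C[Mg]Br
Why: Grignard 1,2-addition of the acetylide to the ketone, after the first equivalent is spent on the hydroxyl proton, should give the tertiary propargylic alcohol as a racemate whose stereocentre is erased in step 7.

Step 6
Reactants: 10 2-ethynylhex-5-ene-1,2-diol
Product: 11 (2-ethynyl-2-hydroxyhex-5-en-1-yl) acetate (racemic)
Conditions: Ac2O (1.1 equiv), pyridine, CH2Cl2, 0 °C
Reagents that add atoms: acetic anhydride, CC(=O)OC(C)=O
Why: Chemoselective O-acylation should take the primary hydroxyl only, the tertiary propargylic hydroxyl being inert under these conditions, and placing the acetate after the Grignard step avoids acyl migration to a magnesium alkoxide.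

Step 7
Reactants: 11 (2-ethynyl-2-hydroxyhex-5-en-1-yl) acetate
Product: 12 (2E)-3-(acetoxymethyl)hepta-2,6-dienal, expected together with its (2Z) isomer
Conditions: Bu4N[ReO4] (10 mol%), 4-MeC6H4SO3H·H2O (10 mol%), CH2Cl2, 25 °C
Reagents that add atoms: none
Why: Meyer–Schuster rearrangement under oxo-rhenium catalysis ([3,3]-shift of the propargylic perrhenate ester to an allenyl perrhenate that collapses to the enal) should avoid the Rupe pathway of tertiary ethynyl carbinols and, unlike a π-acidic gold catalyst, leave the 1,6-enyne alone; the C2=C3 mixture is acceptable because both isomers give the same dienamine in step 9.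

Step 8
Reactants: 6 (5E)-6,10-dimethyl-2-methylideneundeca-5,9-dienal; 12 (2E)-3-(acetoxymethyl)hepta-2,6-dienal (with its 2Z isomer)
Product: 13 (2E,6E,10E)-3-(acetoxymethyl)-7-formyl-11,15-dimethylhexadeca-2,6,10,14-tetraenal, carried together with its (2Z) isomer
Conditions: [1,3-bis(2,4,6-trimethylphenyl)imidazolidin-2-ylidene]dichloro(2-isopropoxybenzylidene)ruthenium (second-generation Hoveyda–Grubbs catalyst, 5 mol%), 6 (2 equiv), 1,4-benzoquinone (10 mol%), CH2Cl2 (0.2 M), 40 °C
Reagents that add atoms: none
Why: Olefin cross-metathesis between a rapidly initiating terminal alkene and an electron-poor 1,1-disubstituted alkene that cannot homodimerize should give the (6E)-trisubstituted enal as the thermodynamic isomer, the conjugated alkene of 12 being inert and the trisubstituted alkenes of the terpenoid chain reacting more slowly at this concentration.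

Step 9
Reactants: 13 (2E,6E,10E)-3-(acetoxymethyl)-7-formyl-11,15-dimethylhexadeca-2,6,10,14-tetraenal (with its 2Z isomer)
Product: 15 [(3S)-2-formyl-3-[(2R,5E)-6,10-dimethyl-1-oxoundeca-5,9-dien-2-yl]cyclopent-1-en-1-yl]methyl acetate, via dienamine 14 (not isolated)
Conditions: (R)-2-[diphenyl(trimethylsilyloxy)methyl]pyrrolidine (20 mol%), PhCO2H (20 mol%), CH2Cl2 (0.05 M), 0 to 25 °C
Reagents that add atoms: none
Why: The amine condenses with the unhindered formyl group of the β,β-disubstituted enal (both C2=C3 isomers of 13 converge) and γ-deprotonation on the acetoxymethyl arm gives the (1E)-dienamine 14, whose α-carbon (C2) adds to the β-carbon (C6 of 13, C3 of the target) of the tethered (6E)-2-alkyl enal; α-deprotonation and γ-reprotonation of the resulting β,γ-unsaturated iminium ion, then hydrolysis, return the C1=C2 bond to conjugation and release the amine. The closest known reaction type is the amine-catalysed crossed intramolecular Rauhut–Currier-type (vinylogous Michael) cyclization of dienals through dienamines, which gives iridoid-type cyclopentenecarbaldehydes. Ring A closes in a 5-(enolexo)-exo-trig mode, with the enamine C=C outside the new ring. C3 is set by the catalyst: its diphenyl(trimethylsilyloxy)methyl group covers one face of the s-trans dienamine and the acceptor adds to the other in a synclinal arrangement with its formyl group under the enamine nitrogen, which for the (R)-amine should give 3S. C8 is set by protonation of the enol formed in the addition, anti to C2 in the conformer of least allylic 1,3-strain, which should give 8R. The step needs one enal to act only as donor and the other only as acceptor, and α- instead of γ-attack: the α-branched enal condenses poorly with a secondary amine, the β,β-disubstituted enal is a poor acceptor, and γ-closure would require a disfavoured endo-type five-membered transition state.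

Compound list
1 | geranyl bromide, (2E)-1-bromo-3,7-dimethylocta-2,6-diene | CC(C)=CCC/C(C)=C/CBr | starting material
2 | 2-(2-bromoethyl)-1,3-dioxolane | BrCCC1OCCO1 | starting material
3 | [2-(1,3-dioxolan-2-yl)ethyl]magnesium bromide | Br[Mg]CCC1OCCO1 | intermediate (not isolated)
4 | 2-[(4E)-5,9-dimethyldeca-4,8-dien-1-yl]-1,3-dioxolane | CC(C)=CCC/C(C)=C/CCCC1OCCO1 | intermediate
5 | (5E)-6,10-dimethylundeca-5,9-dienal | CC(C)=CCC/C(C)=C/CCCC=O | intermediate
6 | (5E)-6,10-dimethyl-2-methylideneundeca-5,9-dienal | CC(C)=CCC/C(C)=C/CCC(=C)C=O | intermediate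
7 | pent-4-enoyl chloride | C=CCCC(=O)Cl | starting material
8 | trimethylsilyl 3-oxo-2-(trimethylsilyloxy)hept-6-enoate (racemic) | C=CCCC(=O)C(O[Si](C)(C)C)C(=O)O[Si](C)(C)C | intermediate (not isolated)
9 | 1-hydroxyhex-5-en-2-one | C=CCCC(=O)CO | intermediate
10 | 2-ethynylhex-5-ene-1,2-diol (racemic) | C#CC(O)(CO)CCC=C | intermediate
11 | (2-ethynyl-2-hydroxyhex-5-en-1-yl) acetate (racemic) | C#CC(O)(COC(C)=O)CCC=C | intermediate
12 | (2E)-3-(acetoxymethyl)hepta-2,6-dienal (2E isomer drawn; 2Z isomer accompanies it) | O=C/C=C(/COC(C)=O)CCC=C | intermediate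
13 | (2E,6E,10E)-3-(acetoxymethyl)-7-formyl-11,15-dimethylhexadeca-2,6,10,14-tetraenal (2E isomer drawn; 2Z isomer accompanies it) | O=C/C=C(/COC(C)=O)CC/C=C(/C=O)CC/C=C(\C)CCC=C(C)C | intermediate (key-step precursor)
14 | (2R)-1-[(1E,6E,10E)-3-(acetoxymethylidene)-7-formyl-11,15-dimethylhexadeca-1,6,10,14-tetraen-1-yl]-2-[diphenyl(trimethylsilyloxy)methyl]pyrrolidine (enol acetate geometry not defined) | C[Si](C)(C)OC(c1ccccc1)(c1ccccc1)[C@H]1CCCN1/C=C/C(=COC(C)=O)CC/C=C(/C=O)CC/C=C(\C)CCC=C(C)C | intermediate (not isolated)
15 | [(3S)-2-formyl-3-[(2R,5E)-6,10-dimethyl-1-oxoundeca-5,9-dien-2-yl]cyclopent-1-en-1-yl]methyl acetate (CNP0280859.2) | CC(=O)OCC1=C(C=O)[C@H]([C@H](C=O)CC/C=C(\C)CCC=C(C)C)CC1 | target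

Total step count: 9.
Longest linear sequence: 6 steps (7 → 9 → 10 → 11 → 12 → 13 → 15); the other branch (1 + 2 → 4 → 5 → 6) has 3 steps before the union.

Steps most likely to fail

Step 9. What may go wrong is non-selective protonation of the C8 enol after ring closure, or later epimerization next to the formyl group, so that 15 is accompanied by its C8 epimer. The fallback sets out from 13 and comes back at 15 and replaces reliance on kinetic protonation by separation and recycling. The cyclization is run as above and the pair is separated by chromatography. The epimer [(3S)-2-formyl-3-[(2S,5E)-6,10-dimethyl-1-oxoundeca-5,9-dien-2-yl]cyclopent-1-en-1-yl]methyl acetate F1 is then re-equilibrated at C8 through its enol with 1,8-diazabicyclo[5.4.0]undec-7-ene (5 mol%) in CH2Cl2 at 0 °C and separated again. C3 is not enolizable and should stay intact, so repeated cycles should funnel material into 15.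

Step 8. What may go wrong is competing metathesis at the isopropylidene terminus (loss of isobutene, chain scrambling) together with slow turnover at the 1,1-disubstituted enal. The fallback uses no metathesis, sets out from 12 and 1 and comes back at 13.
- The terminal alkene of 12 is cleaved selectively (O3, CH2Cl2, −78 °C, then Me2S; the conjugated alkene is deactivated) to the dialdehyde (2E)-3-(acetoxymethyl)hex-2-enedial F2, with its 2Z isomer.
- In parallel 1 is alkylated with the lithium enolate of tert-butyl acetate (LiN(i-Pr)2, THF, −78 °C) to tert-butyl (4E)-5,9-dimethyldeca-4,8-dienoate F3.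
- F3 is reduced with LiAlH4 to (4E)-5,9-dimethyldeca-4,8-dien-1-ol F4, which is converted with CBr4 and PPh3 into (4E)-1-bromo-5,9-dimethyldeca-4,8-diene F5.
- F5 is heated with PPh3 in MeCN to give [(4E)-5,9-dimethyldeca-4,8-dien-1-yl]triphenylphosphonium bromide F6.
- Deprotonation of F6 with n-BuLi and C-formylation of the ylide with HCO2Et give the stabilized ylide (5E)-6,10-dimethyl-2-(triphenyl-λ5-phosphanylidene)undeca-5,9-dienal F7.
- Wittig olefination of F2 with F7 (benzene, 60 °C) should occur at the saturated formyl group, which is more electrophilic than the conjugated one, and give 13 with the (6E) geometry typical of formyl-stabilized ylides.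

Step 7. What may go wrong is a stalled or diverted 1,3-transposition: ionization is slowed by the acetoxymethyl group, and Rupe-type dehydration or participation of the acetoxy group may compete. The fallback sets out from 9 and comes back at 12.
- CH2=CHMgBr (3 equiv, THF, −20 °C) adds to 9 to give 2-ethenylhex-5-ene-1,2-diol F8.
- Selective acetylation as in step 6 gives (2-ethenyl-2-hydroxyhex-5-en-1-yl) acetate F9.
- Oxidative 1,3-transposition of this tertiary allylic alcohol with pyridinium chlorochromate [C5H5NH][CrO3Cl] in CH2Cl2 (Babler–Dauben oxidation: [3,3]-shift of the chromate ester, then oxidation at the primary allylic position) should give 12.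

Further compounds
F1 | step 9 | [(3S)-2-formyl-3-[(2S,5E)-6,10-dimethyl-1-oxoundeca-5,9-dien-2-yl]cyclopent-1-en-1-yl]methyl acetate | CC(=O)OCC1=C(C=O)[C@H]([C@@H](C=O)CC/C=C(\C)CCC=C(C)C)CC1
F2 | step 8 | (2E)-3-(acetoxymethyl)hex-2-enedial | O=C/C=C(/COC(C)=O)CCC=O
F3 | step 8 | tert-butyl (4E)-5,9-dimethyldeca-4,8-dienoate | CC(C)=CCC/C(C)=C/CCC(=O)OC(C)(C)C
F4 | step 8 | (4E)-5,9-dimethyldeca-4,8-dien-1-ol | CC(C)=CCC/C(C)=C/CCCO
F5 | step 8 | (4E)-1-bromo-5,9-dimethyldeca-4,8-diene | CC(C)=CCC/C(C)=C/CCCBr
F6 | step 8 | [(4E)-5,9-dimethyldeca-4,8-dien-1-yl]triphenylphosphonium bromide | CC(C)=CCC/C(C)=C/CCC[P+](c1ccccc1)(c1ccccc1)c1ccccc1.[Br-]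
F7 | step 8 | (5E)-6,10-dimethyl-2-(triphenyl-λ5-phosphanylidene)undeca-5,9-dienal | CC(C)=CCC/C(C)=C/CCC(C=O)=P(c1ccccc1)(c1ccccc1)c1ccccc1
F8 | step 7 | 2-ethenylhex-5-ene-1,2-diol | C=CC(O)(CO)CCC=C
F9 | step 7 | (2-ethenyl-2-hydroxyhex-5-en-1-yl) acetate | C=CC(O)(COC(C)=O)CCC=C
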